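The quinone ring (C1 carbonyl, C2–OH, C3–henicosyl, C4 carbonyl, C5–OH, C6–CH3) is cut into the four-carbon piece C2–C3–C4–C5, a squaric ester that already carries three of the four ring oxygens, and the two-carbon piece C6–C1, the silyl ynol ether of propyne. The key step exploits the alternation of four oxygen-bearing carbons with two para alkyl-bearing carbons. Heating cyclobutenone 7 with siloxypropyne 11 should insert the alkyne into the C2–C5 bond (vinylketene, [2+2], 4π opening, 6π closure), forming C1–C2 and C5–C6 at once. The product is the hexasubstituted benzene 16 at the tetrahydroxybenzene oxidation level, which only needs unmasking and air oxidation.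

Key step: step 5

Remark: 1-bromohenicosane is taken as a purchasable long-chain bromide, and all cyclobutenes with a stereocentre are carried as racemates because every such centre becomes trigonal before the achiral target.

Step 1
Reactants: 1 diisopropyl squarate
Product: 2 4-hydroxy-2,3-di(propan-2-yloxy)cyclobut-2-en-1-one
Conditions: LiAlH(Ot-Bu)3 (1.1 equiv), THF, −78 → −30 °C; aq. work-up
Reagents that add atoms: none
Why: Chemoselective 1,2-hydride reduction, in which the bulky LiAlH(Ot-Bu)3 should reduce one vinylogous-ester carbonyl of the squarate and the resulting alkoxide should stop further reduction; the new centre needs no control because it becomes trigonal later.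

Step 2
Reactants: 2 4-hydroxy-2,3-di(propan-2-yloxy)cyclobut-2-en-1-one
Product: 3 4-[tert-butyl(dimethyl)silyl]oxy-2,3-di(propan-2-yloxy)cyclobut-2-en-1-one
Conditions: TBSCl, imidazole, DMF, 0 °C → rt
Reagents that add atoms: tert-butyldimethylsilyl chloride, CC(C)(C)[Si](C)(C)Cl
Why: Imidazole-mediated silyl ether formation masks the secondary hydroxyl so that it cannot quench the Grignard reagent, ionise in step 3 or lactonise onto the ketene in step 5.

Step 3
Reactants: 3 4-[tert-butyl(dimethyl)silyl]oxy-2,3-di(propan-2-yloxy)cyclobut-2-en-1-one; 4 1-bromohenicosane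
Product: 7 4-[tert-butyl(dimethyl)silyl]oxy-3-henicosyl-2-(propan-2-yloxy)cyclobut-2-en-1-one, via henicosylmagnesium bromide 5 (not isolated), via bromomagnesium cyclobutenolate adduct 6 (not isolated)
Conditions: 4, Mg, THF, 50 °C; then 3, THF, −78 → −40 °C; then (CF3CO)2O, −78 → 0 °C; aq. NaHCO3
Reagents that add atoms: water, O
Why: Grignard 1,2-addition to the only carbonyl group, followed by trifluoroacetylation, ionisation to the isopropoxy-stabilised cyclobutenyl cation and hydrolysis (the 1,3-carbonyl transposition of squarate adducts, a Stork–Danheiser-type sequence), should place the henicosyl group on the ring double bond next to the silyloxy carbon, while enolisation of 3 is excluded because it would give a cyclobutadienolate.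

Step 4
Reactants: 8 propyne
Product: 11 tri(propan-2-yl)(prop-1-yn-1-yloxy)silane, via 1-propynyllithium 9 (not isolated), via lithium propynolate 10 (not isolated)
Conditions: n-BuLi, THF, −78 °C; t-BuOOLi (from t-BuOOH and LiN(SiMe3)2), THF, −78 → 0 °C; then TIPSOTf, −78 °C → rt
Reagents that add atoms: tert-butyl hydroperoxide, CC(C)(C)OO; triisopropylsilyl trifluoromethanesulfonate, CC(C)[Si](OS(=O)(=O)C(F)(F)F)(C(C)C)C(C)C
Why: Electrophilic oxygen transfer from lithium tert-butyl peroxide to the lithium acetylide should give the ynolate, which the bulky silyl triflate traps on oxygen (O-silylation of an ynolate), a known entry to triisopropylsiloxyalkynes.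

Step 5
Reactants: 7 4-[tert-butyl(dimethyl)silyl]oxy-3-henicosyl-2-(propan-2-yloxy)cyclobut-2-en-1-one; 11 tri(propan-2-yl)(prop-1-yn-1-yloxy)silane
Product: 16 2-[tert-butyl(dimethyl)silyl]oxy-3-henicosyl-6-methyl-4-(propan-2-yloxy)-5-[tri(propan-2-yl)silyl]oxyphenol, via silyloxyvinylketene 12 (not isolated), via alkenylcyclobutenone 13 (not isolated), via dienylketene 14 (not isolated), via cyclohexadienone 15 (not isolated)
Conditions: 11 (2.5 equiv), toluene, 80 → 110 °C, sealed tube, argon
Reagents that add atoms: none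
Why: Heating should open 7 by conrotatory 4π ring opening (silyloxy group turning outward) to vinylketene 12, whose ketene C=C adds ynol ether 11 in a [2+2] cycloaddition to give 13; this opens again (isopropoxy outward, alkenyl inward) to the (Z)-dienylketene 14, which closes to dienone 15 and tautomerises to phenol 16. The closest known reaction type is the Danheiser benzannulation of cyclobutenones with siloxyalkynes. The transient four-membered ring closes by [2+2] cycloaddition and the benzene ring by disrotatory 6π electrocyclisation, which rejoins C4 and C5 after the alkyne carbons C6 and C1 have entered between C5 and C2. The only new stereocentres (the quaternary carbon of 13 and C6 of 15) are transient and vanish on aromatisation, so none needs control. The step needs regioselectivity in the [2+2] event, and the polarisation of the partners secures it: the nucleophilic methyl-bearing alkyne carbon bonds to the electrophilic ketene carbonyl carbon (C5) and the siloxy-bearing carbon to the ketene α-carbon (C2). It also needs the alkyne to outrun ketene dimerisation, which excess 11 and the reversible ring opening should favour.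

Step 6
Reactants: 16 2-[tert-butyl(dimethyl)silyl]oxy-3-henicosyl-6-methyl-4-(propan-2-yloxy)-5-[tri(propan-2-yl)silyl]oxyphenol
Product: 19 3-henicosyl-2,5-dihydroxy-6-methylcyclohexa-2,5-diene-1,4-dione, via trihydroxybenzene 17 (not isolated), via isopropoxy hydroxyquinone 18 (not isolated)
Conditions: Bu4NF (2.5 equiv), THF, 0 °C → rt, open to air; then 2 M NaOH aq, MeOH, 50 °C; then 2 M HCl
Reagents that add atoms: sodium hydroxide, [Na+].[OH-]
Why: Fluoride should cleave both aryl silyl ethers, air should oxidise the resulting 1,2,4-trihydroxybenzene to the hydroxy-para-quinone (autoxidation of a hydroxyhydroquinone), and hydroxide should then replace the isopropoxy group by addition–elimination at the vinylogous ester carbon C2 before acidification.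

Compound list

1 | diisopropyl squarate (3,4-di(propan-2-yloxy)cyclobut-3-ene-1,2-dione) | CC(C)OC1=C(OC(C)C)C(=O)C1=O | starting material
2 | 4-hydroxy-2,3-di(propan-2-yloxy)cyclobut-2-en-1-one (racemic) | CC(C)OC1=C(OC(C)C)C(=O)C1O | intermediate
3 | 4-[tert-butyl(dimethyl)silyl]oxy-2,3-di(propan-2-yloxy)cyclobut-2-en-1-one (racemic) | CC(C)OC1=C(OC(C)C)C(=O)C1O[Si](C)(C)C(C)(C)C | intermediate
4 | 1-bromohenicosane | CCCCCCCCCCCCCCCCCCCCCBr | starting material
5 | henicosylmagnesium bromide | CCCCCCCCCCCCCCCCCCCCC[Mg]Br | intermediate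
6 | bromomagnesium 4-[tert-butyl(dimethyl)silyl]oxy-1-henicosyl-2,3-di(propan-2-yloxy)cyclobut-2-en-1-olate (racemic mixture of diastereomers) | CCCCCCCCCCCCCCCCCCCCCC1(O[Mg]Br)C(OC(C)C)=C(OC(C)C)C1O[Si](C)(C)C(C)(C)C | intermediate
7 | 4-[tert-butyl(dimethyl)silyl]oxy-3-henicosyl-2-(propan-2-yloxy)cyclobut-2-en-1-one (racemic) | CCCCCCCCCCCCCCCCCCCCCC1=C(OC(C)C)C(=O)C1O[Si](C)(C)C(C)(C)C | intermediate
8 | propyne | CC#C | starting material
9 | 1-propynyllithium | CC#C[Li] | intermediate
10 | lithium prop-1-yn-1-olate | CC#C[O-].[Li+] | intermediate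
11 | tri(propan-2-yl)(prop-1-yn-1-yloxy)silane | CC#CO[Si](C(C)C)(C(C)C)C(C)C | intermediate
12 | (E)-4-[tert-butyl(dimethyl)silyl]oxy-3-henicosyl-2-(propan-2-yloxy)buta-1,3-dien-1-one | CCCCCCCCCCCCCCCCCCCCC/C(=C\O[Si](C)(C)C(C)(C)C)C(OC(C)C)=C=O | intermediate
13 | 4-{(E)-1-[tert-butyl(dimethyl)silyl]oxytricos-1-en-2-yl}-2-methyl-4-(propan-2-yloxy)-3-[tri(propan-2-yl)silyl]oxycyclobut-2-en-1-one (racemic) | CCCCCCCCCCCCCCCCCCCCC/C(=C\O[Si](C)(C)C(C)(C)C)C1(OC(C)C)C(=O)C(C)=C1O[Si](C(C)C)(C(C)C)C(C)C | intermediate
14 | (3Z,5E)-6-[tert-butyl(dimethyl)silyl]oxy-5-henicosyl-2-methyl-4-(propan-2-yloxy)-3-[tri(propan-2-yl)silyl]oxyhexa-1,3,5-trien-1-one | CCCCCCCCCCCCCCCCCCCCC/C(=C\O[Si](C)(C)C(C)(C)C)/C(OC(C)C)=C(/O[Si](C(C)C)(C(C)C)C(C)C)C(C)=C=O | intermediate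
15 | 6-[tert-butyl(dimethyl)silyl]oxy-5-henicosyl-2-methyl-4-(propan-2-yloxy)-3-[tri(propan-2-yl)silyl]oxycyclohexa-2,4-dien-1-one (racemic) | CCCCCCCCCCCCCCCCCCCCCC1=C(OC(C)C)C(O[Si](C(C)C)(C(C)C)C(C)C)=C(C)C(=O)C1O[Si](C)(C)C(C)(C)C | intermediate
16 | 2-[tert-butyl(dimethyl)silyl]oxy-3-henicosyl-6-methyl-4-(propan-2-yloxy)-5-[tri(propan-2-yl)silyl]oxyphenol | CCCCCCCCCCCCCCCCCCCCCc1c(OC(C)C)c(O[Si](C(C)C)(C(C)C)C(C)C)c(C)c(O)c1O[Si](C)(C)C(C)(C)C | intermediate
17 | 6-henicosyl-3-methyl-5-(propan-2-yloxy)benzene-1,2,4-triol | CCCCCCCCCCCCCCCCCCCCCc1c(OC(C)C)c(O)c(C)c(O)c1O | intermediate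
18 | 3-henicosyl-5-hydroxy-6-methyl-2-(propan-2-yloxy)cyclohexa-2,5-diene-1,4-dione | CCCCCCCCCCCCCCCCCCCCCC1=C(OC(C)C)C(=O)C(C)=C(O)C1=O | intermediate
19 | 3-henicosyl-2,5-dihydroxy-6-methylcyclohexa-2,5-diene-1,4-dione | CCCCCCCCCCCCCCCCCCCCCC1=C(O)C(=O)C(C)=C(O)C1=O | target

Total step count: 6. Longest linear sequence: 5 steps (steps 1, 2, 3, 5 and 6); step 4 is a one-step side branch.

Steps most likely to fail

1. Step 5. The transient silyloxyvinylketene may dimerise or re-close faster than the ynol ether adds, or the cascade may stall at the alkenylcyclobutenone. The fallback sets out from 1 and comes back at 19, and makes the same two ring bonds in two stages without bimolecular capture of a ketene (Moore rearrangement). 1-Lithio-1-methoxypropa-1,2-diene F1 (methoxyallene, n-BuLi, THF, −78 °C) is added to 1 and the alkoxide is silylated in the flask (Me3SiCl) to give silyl ether F2. Grignard reagent 5 and then (CF3CO)2O, as in step 3, should transpose it to cyclobutenone F3. Bu4NF/AcOH (THF, 0 °C) should free carbinol F4. In toluene at 110 °C this should open (4π) and close onto the central allene carbon (6π) to the hydroxy ortho-quinone methide F5, which should tautomerise to the dialkoxyquinone F6. NaOH and then HCl, as in the second half of step 6, should hydrolyse both vinylogous esters to 19. Here C1–C2 arises in the 1,2-addition and C5–C6 in the electrocyclisation.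

2. Step 3. The trifluoroacetylated adduct may ionise along another path (loss of the silyloxy group) or hydrolysis may strip the second isopropoxy group. The fallback sets out from 3 and comes back at 7 without any ionisation: copper-catalysed conjugate addition–elimination of Grignard reagent 5 on the vinylogous ester 3 (CuBr·SMe2 10 mol %, THF, −78 → −20 °C) should replace the β-isopropoxy group directly by the henicosyl group.

3. Step 6. Displacement of isopropoxide from the hydroxyquinone anion may be slow while base and peroxide erode the electron-rich ring. The fallback sets out from 16 and comes back at 19 by removing the isopropyl group before any oxidation. BCl3 (CH2Cl2, −78 → 0 °C) should cleave the isopropyl aryl ether to the hydroquinone bis-silyl ether F7. Bu4NF (THF, open to air) should then give the tetrol F8, which air should oxidise to 19.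

Further compounds

F1 | step 5 | 1-lithio-1-methoxypropa-1,2-diene | [Li]C(OC)=C=C
F2 | step 5 | 4-(1-methoxypropa-1,2-dien-1-yl)-2,3-di(propan-2-yloxy)-4-(trimethylsilyloxy)cyclobut-2-en-1-one (racemic) | C=C=C(OC)C1(O[Si](C)(C)C)C(OC(C)C)=C(OC(C)C)C1=O
F3 | step 5 | 3-henicosyl-4-(1-methoxypropa-1,2-dien-1-yl)-2-(propan-2-yloxy)-4-(trimethylsilyloxy)cyclobut-2-en-1-one (racemic) | CCCCCCCCCCCCCCCCCCCCCC1=C(OC(C)C)C(=O)C1(O[Si](C)(C)C)C(OC)=C=C
F4 | step 5 | 3-henicosyl-4-hydroxy-4-(1-methoxypropa-1,2-dien-1-yl)-2-(propan-2-yloxy)cyclobut-2-en-1-one (racemic) | CCCCCCCCCCCCCCCCCCCCCC1=C(OC(C)C)C(=O)C1(O)C(OC)=C=C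
F5 | step 5 | 3-henicosyl-4-hydroxy-5-methoxy-6-methylidene-2-(propan-2-yloxy)cyclohexa-2,4-dien-1-one | CCCCCCCCCCCCCCCCCCCCCC1=C(OC(C)C)C(=O)C(=C)C(OC)=C1O
F6 | step 5 | 3-henicosyl-5-methoxy-6-methyl-2-(propan-2-yloxy)cyclohexa-2,5-diene-1,4-dione | CCCCCCCCCCCCCCCCCCCCCC1=C(OC(C)C)C(=O)C(C)=C(OC)C1=O
F0 | step 3 | none | none
F7 | step 6 | 2-[tert-butyl(dimethyl)silyl]oxy-3-henicosyl-6-methyl-5-[tri(propan-2-yl)silyl]oxybenzene-1,4-diol | CCCCCCCCCCCCCCCCCCCCCc1c(O)c(O[Si](C(C)C)(C(C)C)C(C)C)c(C)c(O)c1O[Si](C)(C)C(C)(C)C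
F8 | step 6 | 3-henicosyl-6-methylbenzene-1,2,4,5-tetrol | CCCCCCCCCCCCCCCCCCCCCc1c(O)c(O)c(C)c(O)c1O
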